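The fraction of starting material left after 4.00 min is the same in alder, at 20 mM, and in oak, at 10 mM: 92.9% against 92.8%. In these flasks a free enzyme turns starting material and second substrate into target.

| flask | starting material | second substrate | free enzyme | remark | time |
|---|---|---|---|---|---|
| alder | 20 mM | 1.1 equiv | 0.02 mol% | run made earlier |  |
| oak | 10 mM | 1.1 equiv | 0.02 mol% | run made earlier |  |
| dusk | 20 mM | 1.10 equiv | 0.02 mol% | everything together at the start | 15 min |
| winter | 20 mM (fed, over 3.0 min) | 1.10 equiv | 0.02 mol% | all else is in the flask from the start; the feed brings no volume worth counting | 15 min |
| noon | 20 mM | 1.10 equiv (fed, over 3.0 min) | 0.02 mol% | all else is in the flask from the start; the feed brings no volume worth counting | 15 min |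
| autumn | 20 mM (fed, over 50 s) | 1.10 equiv | 0.02 mol% | all else is in the flask from the start; the feed brings no volume worth counting | 15 min |
| summer | 20 mM | 1.10 equiv (in portions, 3, over 3.0 min) | 0.02 mol% | first portion at the start, last at 3.0 min | 15 min |

| run | time / min | target / % | starting material / % |
|---|---|---|---|
| alder | 1.33 | 1.8 | 96.4 |
| alder | 2.50 | 6.7 | 95.7 |
| alder | 4.00 | 7.9 | 92.9 |
| alder | 5.00 | 10.0 | 92.1 |
| alder | 6.00 | 12.2 | 89.7 |
| alder | 8.00 | 16.3 | 84.0 |
| alder | 10.0 | 19.3 | 81.7 |
| oak | 0.250 | 0.8 | 99.6 |
| oak | 0.667 | 0 | 100.5 |
| oak | 1.33 | 1.5 | 97.8 |
| oak | 2.00 | 4.2 | 95.8 |
| oak | 2.50 | 6.7 | 97.8 |
| oak | 4.00 | 9.5 | 92.8 |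
| oak | 5.00 | 10.9 | 88.7 |

(scatter of a reading: 1 percentage point)

* the best flask by amount of target, in percent of the starting material charged; "all alike" if 1.5 percentage points covers them all (dusk / winter / noon / autumn / summer / all alike)
* amount of target at the end, in percent of the starting material charged, dusk
* amount of target at the end, in percent of the starting material charged, winter
* amount of target at the end, in percent of the starting material charged, noon
* amount of target at the end, in percent of the starting material charged, autumn
* amount of target at the end, in percent of the starting material charged, summer

- a reading or a percentage of target counts all its forms, free or not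

The loading is 0.02 mol% in both runs, so the enzyme concentration fell along with the starting material while the fraction spent per minute held. The readings thus fit a rate that follows the enzyme, zero order in both substrates over this range. It is reckoned here on the fraction left, which in the readings falls on a nearly straight line. The last alder reading, good to 1 percentage point, stands at 81.7% after 10.0 min, which gives an emptying time 54.6 min, the time that line needs to reach nil, and a slope of 0.0183 /min of the charge. The fraction left is one minus the time over the emptying time. If the rate follows the enzyme, the emptying time goes inversely with the loading, which is the same in both runs and so is not tested by them.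

On this line, left and spent cross at 27.3 min, later than the asked time and beyond the last reading. On this reckoning the knee comes at the emptying time, where the line meets its level, nil starting material, because starting material is the limiting reagent against 1.10 equiv of second substrate. At 15 min this reckoning leaves 72.5% and gives 27.4% of target for dusk. A late start of 0.820 min would cost the margin. Winter's feed brings starting material 18.2 times faster than the line spends it, so this reckoning expects little loss.

The forecast stands higher, at 30.5% for dusk (27.5% to 33%), 30% for winter, 30% for noon, 30.3% for autumn and 30.4% for summer, and it says: “All flasks come out alike”.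

The flasks give 28.3% for dusk, 27.7% for winter, 27.9% for noon, 28.2% for autumn and 28.2% for summer, so the answer is all alike.

    free enzyme + target ⇌ idle complex, settled at all times (K = 74.8 /M)
    starting material + free enzyme ⇌ first complex (K = 250 /M, k = 19100 /M/s)
    second complex → free enzyme + target (k = 2.25 /s)
    first complex ⇌ loaded enzyme + first product (K = 0.0360 M, k = 7.51 /s)
    second substrate + target ⇌ idle adduct, settled at all times (K = 375 /M)
    first product → by-product carried off (k = 0.00274 /s)
    second substrate + loaded enzyme ⇌ second complex (K = 1600 /M, k = 16500 /M/s)

The gap between dusk and winter, read on the line, is a late start of 0.341 min, shorter than the margin's 0.820 min. A neighbour of summer at 0.008 mol% has its emptying time stretched to 137 min, which leaves 89.1%, and it holds 88.6%. Summer has not come to rest: 72% of its starting material remains at 15 min, and its emptying time lies well inside ten times that span. After 150 min summer's target stands at >99.9%.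

All runs are simulated on assumed constants; noise was put on by code.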